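Start from a ratio: the G plateau in grey, averaged from 2.50 d on, is 20.6%, and in blue, averaged from 2.50 d on, it is 15.7%. That is 1.31 to one, for 2.90 times the [E].

| flask | Z | D | E | remark | time |
|---|---|---|---|---|---|
| grey | 20 mM | 12 mM | 9.3 mM | run made earlier |  |
| blue | 20 mM | 12 mM | 27 mM | run made earlier |  |
| autumn | 20 mM | 12.0 mM | 15.0 mM |  | 12 d |
| dawn | 20 mM | 12.0 mM | 25.0 mM |  | 12 d |
| summer | 20 mM | 12.0 mM | 40.0 mM |  | 12 d |

| run | time / d | G / % | Z / % |
|---|---|---|---|
| grey | 0.500 | 13.9 | 23.3 |
| grey | 0.833 | 17.3 | 12.8 |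
| grey | 1.04 | 18.4 | 8.4 |
| grey | 1.67 | 18.6 | 3.9 |
| grey | 2.50 | 20.4 | 0.9 |
| grey | 4.00 | 20.9 | 0.9 |
| grey | 6.00 | 20.5 | 0 |
| blue | 0.333 | 8.3 | 33.9 |
| blue | 0.833 | 12.4 | 13.3 |
| blue | 1.67 | 14.9 | 3.4 |
| blue | 2.50 | 15.3 | 1.8 |
| blue | 4.00 | 15.1 | 0.2 |
| blue | 5.00 | 16.6 | 1.2 |
| blue | 6.00 | 15.7 | 0.2 |

(each reading ± 0.5 percentage points)

- amount of G at the end, in percent of the Z charged for autumn, dawn, summer, in this order
- the shape of the row from first to last (falls all the way / hardly changes / rises all the way / rises, then falls / falls, then rises)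

- "hardly changes" means that all values lie within two and a half points (for a concentration: within two and a half percent of the largest)

Z falls alike in the two runs, at 12.8% in grey and 13.3% in blue at 0.833 d, and it reads 0% and 0.2% at 6.00 d. The asked 12 d lies later, so read plateaus.

Treat E as a competitor: draw the reciprocal of G as a straight line in [E]. Take the even case as the zero of the scale: the two plateaus put it at 47.0 mM, and E-half is this [E], at which G stands on the line at half of its value without E. The same plateaus put the value without E at 24.7%. Divide that value by one plus [E] over E-half. My row is 18.7%, 16.1%, 13.3%.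

The forecast, holding that “E seems to act on selectivity”, gives 18.8%, 16.1%, 13.3%, falls all the way, above mine at the first point.

The flasks give 19.1%, 16.5%, 13.6%: falls all the way.

    E + J → Q (k = 2900 M⁻¹ h⁻¹)
    D + J → G (k = 5600 M⁻¹ h⁻¹)
    Z → J (k = 0.0560 h⁻¹)
    J → L (k = 53.0 h⁻¹)
    2 Z → X (k = 3.40 M⁻¹ h⁻¹)

Carry autumn's G across with E-half, multiplying by the ratio of the two divisors: summer comes to 13.6% against 13.6%, and dawn to 16.4% against 16.5%. In autumn, 2 Z → X has half of its turnover behind it by 0.119 d, Z → J by 0.322 d and D + J → G by 0.298 d. Z, the limiting reagent, is at 0.00918% by 6.00 d, with 82% of E left at 12.0 d, and autumn's G reads 19.1% at 6.00 d and 19.1% at 120 d.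

The earlier runs and the new flask are simulated with constants of no real substance; scatter was added.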